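**Retrosynthetic overview**
1. Target 21 ⇐ silyl-protected 20 ⇐ ester C–O bond by anti opening of oxirane 14 at C6 with benzoic acid 19 (C6 inverted, C7 kept).
2. Pyran ring of 14 ⇐ amine-relayed O–C3 closure of hydroxymethyl enynone 12; its C1–O bond and the C4a=C8a alkene ⇐ singlet-oxygen ene reaction of α-methylene ketone 10.
3. C4a–C4 bond ⇐ light-driven, copper-catalysed dealkenylative alkynylation of carvone oxide 7 with enyne ester 5 (key step, new).
4. 7 ⇐ (R)-carvone (epoxidation anti to the isopropenyl group sets both stereocentres); 5 ⇐ ylide olefination of a silyl ynal; 19 ⇐ ortho-lithiation/carboxylation of a silylated catechol.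
5. Ring order: carbocycle (bought) → oxirane → pyran (last ring formed); the arene is bought.

Assumption: 1, 2, 6 and 15 are catalogue compounds; 9 and 10 are carried as epimer mixtures at the alkyne-bearing ring carbon, which becomes sp2 in step 5.

**Route**

Step 1
Reactants: 1 3-(trimethylsilyl)prop-2-ynal; 2 (triphenylphosphoranylidene)ketene
Product: 5 2-(trimethylsilyl)ethyl (E)-pent-2-en-4-ynoate, via ester ylide 3 (not isolated), via C-silyl enyne ester 4 (not isolated)
Conditions: Me3SiCH2CH2OH, THF, 60 °C; then 1, rt; then AcOH, Bu4NF, −20 °C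
Reagents that add atoms: 2-(trimethylsilyl)ethanol, C[Si](C)(C)CCO
Why: Bestmann three-component Wittig olefination: the alcohol adds to the cumulated ylide to give stabilised ylide 3, which olefinates ynal 1 E-selectively, and buffered fluoride then removes only the alkynyl silyl group.

Step 2
Reactants: 6 (R)-carvone
Product: 7 (1R,4R,6R)-1-methyl-4-(prop-1-en-2-yl)-7-oxabicyclo[4.1.0]heptan-2-one
Conditions: 30% H2O2, NaOH (cat.), MeOH, 0 °C
Reagents that add atoms: hydrogen peroxide, OO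
Why: Weitz–Scheffer nucleophilic epoxidation: hydroperoxide adds to the enone face opposite the C5 isopropenyl group, so the purchased stereocentre fixes both oxirane carbons as (1R,6R).

Step 3
Reactants: 7 carvone oxide; 5 enyne ester
Product: 9 2-(trimethylsilyl)ethyl (E)-5-[(1R,6R)-1-methyl-2-oxo-7-oxabicyclo[4.1.0]heptan-4-yl]pent-2-en-4-ynoate (C4 epimers), via methoxy hydroperoxide 8 (not isolated)
Conditions: O3, CH2Cl2/MeOH (4:1), −78 °C; N2 purge, evaporate cold; then 5 (1.5 equiv), Cu(MeCN)4PF6 (10 mol %), 4,4',4''-tri-tert-butyl-2,2':6',2''-terpyridine (12 mol %), K3PO4, MeCN, 450 nm LEDs, 0 °C to rt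
Reagents that add atoms: none
Why: Proposed new method: Criegee ozonolysis in methanol turns the isopropenyl group into α-methoxy hydroperoxide 8, the blue-light-excited monovalent copper acetylide of 5 reduces its O–O bond, the alkoxy radical fragments by β-scission (loss of methyl acetate) to the ring C4 radical, and this is captured by the divalent copper acetylide and released from trivalent copper by C(sp3)–C(sp) reductive elimination; the closest known reactions are iron- and copper-mediated dealkenylative couplings of such ozonolysis-derived hydroperoxides and the photoinduced copper-catalysed radical alkynylation of redox-active esters with terminal alkynes; the new C4 centre forms as an epimer mixture that is erased in step 5, and the oxirane centres are untouched.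

Step 4
Reactants: 9 alkynyl epoxy ketone
Product: 10 2-(trimethylsilyl)ethyl (E)-5-[(1R,6R)-1-methyl-3-methylidene-2-oxo-7-oxabicyclo[4.1.0]heptan-4-yl]pent-2-en-4-ynoate (C4 epimers)
Conditions: (CH2O)n, i-Pr2NH·CF3CO2H (1 equiv), CF3CO2H (10 mol %), THF, 60 °C; used crude
Reagents that add atoms: formaldehyde (as paraformaldehyde), C=O
Why: Mannich-type α-methylenation (iminium addition, then β-elimination of the amine): C3 is the only enolisable position because C1 is quaternary, no stereocentre is formed and the oxirane is untouched.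

Step 5
Reactants: 10 α-methylene ketone
Product: 12 2-(trimethylsilyl)ethyl (E)-5-[(1R,6R)-3-(hydroxymethyl)-1-methyl-2-oxo-7-oxabicyclo[4.1.0]hept-3-en-4-yl]pent-2-en-4-ynoate, via allylic hydroperoxide 11 (not isolated)
Conditions: O2, 5,10,15,20-tetraphenylporphyrin (0.5 mol %), CH2Cl2, white LEDs, −20 °C; then PPh3 (1.0 equiv), −20 to 0 °C
Reagents that add atoms: dioxygen, O=O
Why: Schenck ene reaction of singlet oxygen (dye-sensitised photooxygenation): in the s-cis α-methylene ketone the only allylic hydrogen is on C4, geminal to the carbonyl, so oxygen adds to the methylene carbon and the alkene moves into the ring (C3=C4), which converges both C4 epimers; PPh3 reduces the hydroperoxide and the oxirane centres are untouched.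

Step 6
Reactants: 12 hydroxymethyl enynone
Product: 14 2-(trimethylsilyl)ethyl (E)-3-[(6R,7R)-6,7-epoxy-7-methyl-8-oxo-5,6,7,8-tetrahydro-1H-isochromen-3-yl]prop-2-enoate, via morpholine dienaminone 13 (not isolated)
Conditions: morpholine (1.1 equiv), MeCN, 0 °C to rt; then pyridinium p-toluenesulfonate (1.5 equiv), 40 °C
Reagents that add atoms: none
Why: 1,6-Aza-Michael addition of morpholine to the alkyne carbon polarised by the ketone (a stronger acceptor than the ester) gives vinylogous amide 13, and acid-promoted addition–elimination by the neighbouring CH2OH (6-exo-trig, loss of morpholinium) closes the 1H-isochromene, avoiding the five-ring closure that direct in-plane attack of the hydroxyl on the alkyne would favour; E geometry and the oxirane are retained.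

Step 7
Reactants: 15 2-hydroxy-3-methoxy-5-methylbenzaldehyde
Product: 16 3-methoxy-5-methylbenzene-1,2-diol
Conditions: 30% H2O2, B(OH)3, H2SO4 (cat.), THF, rt
Reagents that add atoms: hydrogen peroxide, OO
Why: Dakin oxidation: peroxide adds to the electron-rich ortho-hydroxybenzaldehyde, the aryl group migrates to oxygen and the aryl formate hydrolyses to the catechol.

Step 8
Reactants: 16 catechol
Product: 17 [(3-methoxy-5-methyl-1,2-phenylene)bis(oxy)]bis(triisopropylsilane)
Conditions: i-Pr3SiOTf (2.4 equiv), 2,6-lutidine, CH2Cl2, 0 °C to rt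
Reagents that add atoms: triisopropylsilyl trifluoromethanesulfonate, CC(C)[Si](C(C)C)(C(C)C)OS(=O)(=O)C(F)(F)F
Why: Silylation of both phenols with the reactive silyl triflate; the bulky, non-coordinating silyl ethers leave the methoxy group as the only ortho-director for step 9.

Step 9
Reactants: 17 bis-silyl ether
Product: 19 2-methoxy-6-methyl-3,4-bis[(triisopropylsilyl)oxy]benzoic acid, via aryllithium 18 (not isolated)
Conditions: n-BuLi, N,N,N',N'-tetramethylethylenediamine, Et2O, 0 °C to rt; then CO2, −78 °C; 1 M HCl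
Reagents that add atoms: carbon dioxide, O=C=O
Why: Directed ortho metalation: the methoxy oxygen guides n-BuLi to the ring hydrogen between OMe and CH3 (the hindered silyl ethers neither coordinate nor expose the other ring hydrogen), and aryllithium 18 is carboxylated by CO2.

Step 10
Reactants: 14 pyran epoxide; 19 benzoic acid
Product: 20 2-(trimethylsilyl)ethyl (E)-3-[(6S,7R)-7-hydroxy-6-({2-methoxy-6-methyl-3,4-bis[(triisopropylsilyl)oxy]benzoyl}oxy)-7-methyl-8-oxo-5,6,7,8-tetrahydro-1H-isochromen-3-yl]prop-2-enoate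
Conditions: 19 (1.5 equiv), Cs2CO3 (0.5 equiv), DMF, 45 °C
Reagents that add atoms: none
Why: SN2 epoxide ring opening by the caesium carboxylate at the secondary carbon C6, anti to the oxirane oxygen, inverts C6 to S and leaves the tertiary C7–O bond intact (7R), giving the trans hydroxy ester; excess acid buffers against E1cB at C5.

Step 11
Reactants: 20 protected ester
Product: 21 (E)-3-[(6S,7R)-6-[(3,4-dihydroxy-2-methoxy-6-methylbenzoyl)oxy]-7-hydroxy-7-methyl-8-oxo-5,6,7,8-tetrahydro-1H-isochromen-3-yl]prop-2-enoic acid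
Conditions: Bu4NF (6 equiv), AcOH (3 equiv), THF/DMF, 0 °C to rt, degassed; pH 4 buffer
Reagents that add atoms: none
Why: Fluoride-induced desilylation: Si–O cleavage of both aryl silyl ethers and β-elimination of the 2-(trimethylsilyl)ethyl ester, with acetic acid buffering to avoid E1cB loss of the C6 ester; neither stereocentre is touched.

**Compound list**
1 | 3-(trimethylsilyl)prop-2-ynal | C[Si](C)(C)C#CC=O | starting material
2 | (triphenylphosphoranylidene)ketene | O=C=C=P(c1ccccc1)(c1ccccc1)c1ccccc1 | starting material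
3 | 2-(trimethylsilyl)ethyl (triphenylphosphoranylidene)acetate | C[Si](C)(C)CCOC(=O)C=P(c1ccccc1)(c1ccccc1)c1ccccc1 | intermediate
4 | 2-(trimethylsilyl)ethyl (E)-5-(trimethylsilyl)pent-2-en-4-ynoate | C[Si](C)(C)C#C/C=C/C(=O)OCC[Si](C)(C)C | intermediate
5 | 2-(trimethylsilyl)ethyl (E)-pent-2-en-4-ynoate | C#C/C=C/C(=O)OCC[Si](C)(C)C | intermediate
6 | (R)-carvone, (5R)-2-methyl-5-(prop-1-en-2-yl)cyclohex-2-en-1-one | CC(=C)[C@H]1CC(=O)C(C)=CC1 | starting material
7 | (1R,4R,6R)-1-methyl-4-(prop-1-en-2-yl)-7-oxabicyclo[4.1.0]heptan-2-one (oxirane trans to isopropenyl) | CC(=C)[C@H]1CC(=O)[C@]2(C)O[C@@H]2C1 | intermediate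
8 | (1R,4R,6R)-4-(1-hydroperoxy-1-methoxyethyl)-1-methyl-7-oxabicyclo[4.1.0]heptan-2-one (both configurations at the peroxy carbon) | COC(C)(OO)[C@H]1CC(=O)[C@]2(C)O[C@@H]2C1 | intermediate
9 | 2-(trimethylsilyl)ethyl (E)-5-[(1R,6R)-1-methyl-2-oxo-7-oxabicyclo[4.1.0]heptan-4-yl]pent-2-en-4-ynoate (C4 epimers) | C[Si](C)(C)CCOC(=O)/C=C/C#CC1CC(=O)[C@]2(C)O[C@@H]2C1 | intermediate
10 | 2-(trimethylsilyl)ethyl (E)-5-[(1R,6R)-1-methyl-3-methylidene-2-oxo-7-oxabicyclo[4.1.0]heptan-4-yl]pent-2-en-4-ynoate (C4 epimers) | C[Si](C)(C)CCOC(=O)/C=C/C#CC1C(=C)C(=O)[C@]2(C)O[C@@H]2C1 | intermediate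
11 | 2-(trimethylsilyl)ethyl (E)-5-[(1R,6R)-3-(hydroperoxymethyl)-1-methyl-2-oxo-7-oxabicyclo[4.1.0]hept-3-en-4-yl]pent-2-en-4-ynoate | C[Si](C)(C)CCOC(=O)/C=C/C#CC1=C(COO)C(=O)[C@]2(C)O[C@@H]2C1 | intermediate
12 | 2-(trimethylsilyl)ethyl (E)-5-[(1R,6R)-3-(hydroxymethyl)-1-methyl-2-oxo-7-oxabicyclo[4.1.0]hept-3-en-4-yl]pent-2-en-4-ynoate | C[Si](C)(C)CCOC(=O)/C=C/C#CC1=C(CO)C(=O)[C@]2(C)O[C@@H]2C1 | intermediate
13 | 2-(trimethylsilyl)ethyl (2E)-5-[(1R,6R)-3-(hydroxymethyl)-1-methyl-2-oxo-7-oxabicyclo[4.1.0]hept-3-en-4-yl]-4-(morpholin-4-yl)penta-2,4-dienoate | C[Si](C)(C)CCOC(=O)/C=C/C(=CC1=C(CO)C(=O)[C@]2(C)O[C@@H]2C1)N1CCOCC1 | intermediate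
14 | 2-(trimethylsilyl)ethyl (E)-3-[(6R,7R)-6,7-epoxy-7-methyl-8-oxo-5,6,7,8-tetrahydro-1H-isochromen-3-yl]prop-2-enoate | C[Si](C)(C)CCOC(=O)/C=C/C1=CC2=C(CO1)C(=O)[C@]3(C)O[C@@H]3C2 | intermediate
15 | 2-hydroxy-3-methoxy-5-methylbenzaldehyde | COc1cc(C)cc(C=O)c1O | starting material
16 | 3-methoxy-5-methylbenzene-1,2-diol | COc1cc(C)cc(O)c1O | intermediate
17 | [(3-methoxy-5-methyl-1,2-phenylene)bis(oxy)]bis(triisopropylsilane) | COc1cc(C)cc(O[Si](C(C)C)(C(C)C)C(C)C)c1O[Si](C(C)C)(C(C)C)C(C)C | intermediate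
18 | {2-methoxy-6-methyl-3,4-bis[(triisopropylsilyl)oxy]phenyl}lithium | COc1c([Li])c(C)cc(O[Si](C(C)C)(C(C)C)C(C)C)c1O[Si](C(C)C)(C(C)C)C(C)C | intermediate
19 | 2-methoxy-6-methyl-3,4-bis[(triisopropylsilyl)oxy]benzoic acid | COc1c(O[Si](C(C)C)(C(C)C)C(C)C)c(O[Si](C(C)C)(C(C)C)C(C)C)cc(C)c1C(=O)O | intermediate
20 | 2-(trimethylsilyl)ethyl (E)-3-[(6S,7R)-7-hydroxy-6-({2-methoxy-6-methyl-3,4-bis[(triisopropylsilyl)oxy]benzoyl}oxy)-7-methyl-8-oxo-5,6,7,8-tetrahydro-1H-isochromen-3-yl]prop-2-enoate | COc1c(O[Si](C(C)C)(C(C)C)C(C)C)c(O[Si](C(C)C)(C(C)C)C(C)C)cc(C)c1C(=O)O[C@H]1CC2=C(COC(/C=C/C(=O)OCC[Si](C)(C)C)=C2)C(=O)[C@]1(C)O | intermediate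
21 | (E)-3-[(6S,7R)-6-[(3,4-dihydroxy-2-methoxy-6-methylbenzoyl)oxy]-7-hydroxy-7-methyl-8-oxo-5,6,7,8-tetrahydro-1H-isochromen-3-yl]prop-2-enoic acid | COc1c(O)c(O)cc(C)c1C(=O)O[C@H]1CC2=C(COC(/C=C/C(=O)O)=C2)C(=O)[C@]1(C)O | target

**Step count**
Total: 11 steps. Longest linear sequence: 7 steps (6 → 7 → 9 → 10 → 12 → 14 → 20 → 21; the branch from 1 is equally long).

**Three steps most likely to fail**

Step 3 (the new photochemical dealkenylative alkynylation). Risks are Glaser dimerisation of 5, reduction of the ring radical and a sluggish acetylide of the electron-poor enyne. The fallback uses known thermal radical chemistry and cross-coupling; it sets out from 7 and returns at 9. Ozonolysis in methanol gives 8 as before; FeSO4·7H2O (2.2 equiv) and 1-methyl-4-({[tri(propan-2-yl)silyl]ethynyl}sulfonyl)benzene then effect divalent-iron reduction, β-scission and radical addition–elimination at the alkynyl sulfone to give (1R,6R)-1-methyl-4-{[tri(propan-2-yl)silyl]ethynyl}-7-oxabicyclo[4.1.0]heptan-2-one F1. Bu4NF/AcOH gives (1R,6R)-4-ethynyl-1-methyl-7-oxabicyclo[4.1.0]heptan-2-one F2. Sonogashira coupling (Pd(PPh3)2Cl2, CuI, Et3N) with 2-(trimethylsilyl)ethyl (E)-3-iodoprop-2-enoate F3 (from commercial (E)-3-iodoacrylic acid, 2-(trimethylsilyl)ethanol and N,N'-dicyclohexylcarbodiimide) gives 9.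

Step 5 (ene reaction on an electron-poor alkene; 10 may also isomerise to the 2-methyl enone or dimerise before it reacts). The fallback is polar and light-free; it sets out from 9, bypasses 10 and returns at 12. LiN(SiMe3)2 (THF, −78 °C) gives the lithium enolate of 9 F4. Alkylation with chloromethyl triisopropylsilyl ether gives 2-(trimethylsilyl)ethyl (E)-5-[(1R,6R)-1-methyl-2-oxo-3-{[(triisopropylsilyl)oxy]methyl}-7-oxabicyclo[4.1.0]heptan-4-yl]pent-2-en-4-ynoate F5. Dehydrogenation with 2-iodoxybenzoic acid (DMSO, 70 °C) gives the enone silyl ether 2-(trimethylsilyl)ethyl (E)-5-[(1R,6R)-1-methyl-2-oxo-3-{[(triisopropylsilyl)oxy]methyl}-7-oxabicyclo[4.1.0]hept-3-en-4-yl]pent-2-en-4-ynoate F6, and HF·pyridine (pyridine, THF) releases 12.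

Step 10 (carboxylate opening of a hindered oxirane next to a vinylogously acidic CH2; E1cB or no reaction are the risks). The fallback separates C–O bond formation from acylation; it sets out from 14 and returns at 20. HClO4 (cat.), THF/H2O, 0 °C opens the oxirane at C6 with inversion to the trans-diol 2-(trimethylsilyl)ethyl (E)-3-[(6S,7R)-6,7-dihydroxy-7-methyl-8-oxo-5,6,7,8-tetrahydro-1H-isochromen-3-yl]prop-2-enoate F7. Acid 19 is converted with 1-chloro-N,N,2-trimethylprop-1-en-1-amine into 2-methoxy-6-methyl-3,4-bis[(triisopropylsilyl)oxy]benzoyl chloride F8. F8 then acylates the secondary hydroxyl of F7 selectively (Et3N, 4-(dimethylamino)pyridine, CH2Cl2) to give 20.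

**Further compounds**
F1 | step 3 | (1R,6R)-1-methyl-4-{[tri(propan-2-yl)silyl]ethynyl}-7-oxabicyclo[4.1.0]heptan-2-one (C4 epimers) | CC(C)[Si](C#CC1CC(=O)[C@]2(C)O[C@@H]2C1)(C(C)C)C(C)C
F2 | step 3 | (1R,6R)-4-ethynyl-1-methyl-7-oxabicyclo[4.1.0]heptan-2-one (C4 epimers) | C#CC1CC(=O)[C@]2(C)O[C@@H]2C1
F3 | step 3 | 2-(trimethylsilyl)ethyl (E)-3-iodoprop-2-enoate | C[Si](C)(C)CCOC(=O)/C=C/I
F4 | step 5 | lithium enolate of 9 | C[Si](C)(C)CCOC(=O)/C=C/C#CC1C=C(O[Li])[C@]2(C)O[C@@H]2C1
F5 | step 5 | 2-(trimethylsilyl)ethyl (E)-5-[(1R,6R)-1-methyl-2-oxo-3-{[(triisopropylsilyl)oxy]methyl}-7-oxabicyclo[4.1.0]heptan-4-yl]pent-2-en-4-ynoate | C[Si](C)(C)CCOC(=O)/C=C/C#CC1C(CO[Si](C(C)C)(C(C)C)C(C)C)C(=O)[C@]2(C)O[C@@H]2C1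
F6 | step 5 | 2-(trimethylsilyl)ethyl (E)-5-[(1R,6R)-1-methyl-2-oxo-3-{[(triisopropylsilyl)oxy]methyl}-7-oxabicyclo[4.1.0]hept-3-en-4-yl]pent-2-en-4-ynoate | C[Si](C)(C)CCOC(=O)/C=C/C#CC1=C(CO[Si](C(C)C)(C(C)C)C(C)C)C(=O)[C@]2(C)O[C@@H]2C1
F7 | step 10 | 2-(trimethylsilyl)ethyl (E)-3-[(6S,7R)-6,7-dihydroxy-7-methyl-8-oxo-5,6,7,8-tetrahydro-1H-isochromen-3-yl]prop-2-enoate | O[C@H]1CC2=C(COC(/C=C/C(=O)OCC[Si](C)(C)C)=C2)C(=O)[C@]1(C)O
F8 | step 10 | 2-methoxy-6-methyl-3,4-bis[(triisopropylsilyl)oxy]benzoyl chloride | COc1c(O[Si](C(C)C)(C(C)C)C(C)C)c(O[Si](C(C)C)(C(C)C)C(C)C)cc(C)c1C(Cl)=O
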